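**Retrosynthetic overview**

1. The target is the all-trans (2S,3R,4S) tetrahydrofuran O1–C2(aryl)–C3(CH2OH)–C4(aroyl)–C5H2. The two phenols are freed last by hydrogenolysis, and the C3 CH2OH is traced back to a C3 vinyl group (oxidative cleavage, then aldehyde reduction).
2. The only ring is disconnected at O1–C5 and C3–C4. The strategy rests on this feature: O1–C2(aryl)–C3 is an opened aryl vinyl oxirane whose C2–O bond is never broken, C5–C4–C(=O)Ar is an intact aryl vinyl ketone, and the vinyl group left on C3 is the masked CH2OH.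
3. Oxirane 6 comes from sinapic acid by benzylation, ester reduction, Sharpless epoxidation, oxidation and Wittig methylenation. Enone 10 comes from acetosyringone by benzylation and α-methylenation.
4. Ring order: the tetrahydrofuran is the only ring formed, and it is closed in the palladium-catalysed (3+2) step.

Key step: step 8

Assumption: both phenols are carried as benzyl ethers to the last step, and the oxirane is built from the cinnamyl alcohol because direct oxidation of a 1-arylbuta-1,3-diene can also take place at its terminal double bond.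

**Route**

Step 1
Reactants: 1 sinapic acid
Product: 2 benzyl (E)-3-(4-benzyloxy-3,5-dimethoxyphenyl)prop-2-enoate
Conditions: BnBr (2.3 equiv), K2CO3 (3 equiv), DMF, 60 °C
Reagents that add atoms: benzyl bromide, BrCc1ccccc1
Why: Williamson-type O-alkylation, in which K2CO3 deprotonates both the carboxylic acid and the hindered phenol and each oxygen displaces bromide from benzyl bromide by SN2, leaving the E alkene untouched.

Step 2
Reactants: 2 benzyl (E)-3-(4-benzyloxy-3,5-dimethoxyphenyl)prop-2-enoate
Product: 3 (E)-3-(4-benzyloxy-3,5-dimethoxyphenyl)prop-2-en-1-ol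
Conditions: iBu2AlH (3 equiv), CH2Cl2, −78 °C; aq. potassium sodium tartrate
Reagents that add atoms: none
Why: Hydride reduction of a conjugated ester with iBu2AlH, which at low temperature should proceed in 1,2-fashion to the allylic alcohol while the aryl benzyl ether and the E alkene are inert.

Step 3
Reactants: 3 (E)-3-(4-benzyloxy-3,5-dimethoxyphenyl)prop-2-en-1-ol
Product: 4 [(2R,3R)-3-(4-benzyloxy-3,5-dimethoxyphenyl)oxiran-2-yl]methanol
Conditions: Ti(OiPr)4 (10 mol %), D-(−)-diethyl tartrate (12 mol %), tBuOOH (2 equiv, in decane), 4 Å molecular sieves, CH2Cl2, −20 °C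
Reagents that add atoms: tert-butyl hydroperoxide, CC(C)(C)OO
Why: Sharpless asymmetric epoxidation, in which the titanium–D-(−)-tartrate complex delivers oxygen to the alkene face that gives the (2R,3R) epoxy alcohol, so that both oxirane stereocentres are set by the reagent and the trans relationship follows from the E alkene.

Step 4
Reactants: 4 [(2R,3R)-3-(4-benzyloxy-3,5-dimethoxyphenyl)oxiran-2-yl]methanol
Product: 5 (2S,3R)-3-(4-benzyloxy-3,5-dimethoxyphenyl)oxirane-2-carbaldehyde (same spatial arrangement as 4; the descriptor at C2 changes only through the priority rules)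
Conditions: SO3·pyridine (3 equiv), DMSO, iPr2NEt, CH2Cl2, 0 °C
Reagents that add atoms: none
Why: Parikh–Doering oxidation (activated DMSO) should convert the primary alcohol to the aldehyde under basic, non-acidic conditions that neither open the acid-sensitive benzylic oxirane nor disturb its stereocentres.

Step 5
Reactants: 5 (2S,3R)-3-(4-benzyloxy-3,5-dimethoxyphenyl)oxirane-2-carbaldehyde
Product: 6 (2R,3R)-2-(4-benzyloxy-3,5-dimethoxyphenyl)-3-ethenyloxirane (trans)
Conditions: Ph3PCH3Br (1.5 equiv), KN(SiMe3)2 (1.4 equiv), THF, −78 °C to 0 °C; chromatography on Et3N-deactivated silica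
Reagents that add atoms: methyltriphenylphosphonium bromide, C[P+](c1ccccc1)(c1ccccc1)c1ccccc1.[Br-]
Why: Wittig methylenation with the non-stabilised ylide Ph3P=CH2 should convert the aldehyde to the vinyl group at low temperature without touching the two oxirane stereocentres.

Step 6
Reactants: 7 acetosyringone
Product: 8 1-(4-benzyloxy-3,5-dimethoxyphenyl)ethanone
Conditions: BnBr (1.2 equiv), K2CO3 (2 equiv), DMF, 60 °C
Reagents that add atoms: benzyl bromide, BrCc1ccccc1
Why: Williamson ether synthesis, in which the phenoxide formed with K2CO3 displaces bromide from benzyl bromide by SN2 while the methyl ketone is not enolised under these conditions.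

Step 7
Reactants: 8 1-(4-benzyloxy-3,5-dimethoxyphenyl)ethanone
Product: 10 1-(4-benzyloxy-3,5-dimethoxyphenyl)prop-2-en-1-one (used fresh), via Mannich base 9 (not isolated)
Conditions: (CH2O)n (2 equiv), iPr2NH2+ CF3CO2− (1 equiv), CF3CO2H (10 mol %), THF, reflux
Reagents that add atoms: paraformaldehyde (formaldehyde), C=O
Why: Mannich-type α-methylenation, in which the iminium ion formed from formaldehyde and the ammonium salt is attacked by the enol of the only enolisable position and the resulting β-amino ketone loses the amine by elimination to give the aryl vinyl ketone.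

Step 8
Reactants: 6 (2R,3R)-2-(4-benzyloxy-3,5-dimethoxyphenyl)-3-ethenyloxirane and 10 1-(4-benzyloxy-3,5-dimethoxyphenyl)prop-2-en-1-one
Product: 12 (2S,3S,4S)-2-(4-benzyloxy-3,5-dimethoxyphenyl)-4-(4-benzyloxy-3,5-dimethoxybenzoyl)-3-ethenyltetrahydrofuran (all-trans), via C4 epimer 11 (not isolated)
Conditions: Pd(PPh3)4 (5 mol %), THF, rt, 10 (1.5 equiv) added over 2 h; then DBU (0.2 equiv), rt
Reagents that add atoms: none
Why: Zerovalent palladium ionises the allylic C–O bond of 6 with inversion to give an alkoxide/π-allylpalladium zwitterion in which the benzylic C2–O bond is untouched; the alkoxide adds to the unsubstituted β-carbon of enone 10 (oxa-Michael, O1–C5) and the resulting ketone enolate attacks the internal allyl carbon anti to palladium (C3–C4), releasing the catalyst. The closest known reaction type is the palladium-catalysed (3+2) cycloaddition of vinyl oxiranes with electron-poor alkenes, a class that includes singly activated acceptors such as enones and nitroalkenes. The tetrahydrofuran closes by 5-exo attack of the enolate on the allyl unit, the remaining double bond ending up exocyclic as the C3 vinyl group. C2 is carried over unchanged from the oxirane; C3 arises by double inversion (net retention) and is therefore trans to the C2 aryl group, and any facial leakage of the allyl complex through its unsubstituted terminus is corrected because closure cis to the aryl group is sterically disfavoured; C4 is set in the closure and, being α to the ketone, is driven to the all-trans isomer by the final DBU treatment. The step needs attack at the internal rather than the terminal allyl carbon (five- versus seven-membered ring) and capture of the zwitterion faster than its hydride-shift isomerisation or oligomerisation of the enone, which the short tether, the unhindered and highly electrophilic vinyl ketone and its slow addition should secure.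

Step 9
Reactants: 12 (2S,3S,4S)-2-(4-benzyloxy-3,5-dimethoxyphenyl)-4-(4-benzyloxy-3,5-dimethoxybenzoyl)-3-ethenyltetrahydrofuran
Product: 14 (2S,3S,4S)-2-(4-benzyloxy-3,5-dimethoxyphenyl)-4-(4-benzyloxy-3,5-dimethoxybenzoyl)tetrahydrofuran-3-carbaldehyde (all-trans; used crude), via vicinal diol 13 (not isolated)
Conditions: OsO4 (2 mol %), NaIO4 (4 equiv), 2,6-lutidine (2 equiv), dioxane/H2O 3:1, rt
Reagents that add atoms: osmium tetroxide, O=[Os](=O)(=O)=O; sodium periodate, [Na+].[O-][I](=O)(=O)=O
Why: Lemieux–Johnson oxidation, in which OsO4 dihydroxylates the only alkene and NaIO4 cleaves the diol to the aldehyde while reoxidising osmium, with 2,6-lutidine buffering the mixture so that the stereocentre α to the β-alkoxy aldehyde is neither epimerised nor lost by elimination.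

Step 10
Reactants: 14 (2S,3S,4S)-2-(4-benzyloxy-3,5-dimethoxyphenyl)-4-(4-benzyloxy-3,5-dimethoxybenzoyl)tetrahydrofuran-3-carbaldehyde
Product: 15 (2S,3R,4S)-2-(4-benzyloxy-3,5-dimethoxyphenyl)-4-(4-benzyloxy-3,5-dimethoxybenzoyl)-3-(hydroxymethyl)tetrahydrofuran (all-trans)
Conditions: NaBH4 (1 equiv), EtOH/CH2Cl2 3:7, −78 °C
Reagents that add atoms: none
Why: Chemoselective borohydride reduction, in which NaBH4 at −78 °C should reduce the unhindered aldehyde much faster than the electron-rich, α-branched aryl ketone, giving the primary alcohol with the three ring stereocentres unchanged.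

Step 11
Reactants: 15 (2S,3R,4S)-2-(4-benzyloxy-3,5-dimethoxyphenyl)-4-(4-benzyloxy-3,5-dimethoxybenzoyl)-3-(hydroxymethyl)tetrahydrofuran
Product: 16 (2S,3R,4S)-2-(4-hydroxy-3,5-dimethoxyphenyl)-4-(4-hydroxy-3,5-dimethoxybenzoyl)-3-(hydroxymethyl)tetrahydrofuran (CID53356211)
Conditions: H2 (1 atm), 10% Pd/C, EtOAc, rt, stopped at full debenzylation
Reagents that add atoms: none
Why: Catalytic hydrogenolysis should cleave the two aryl benzyl ethers far faster than the dialkyl benzylic C2–O1 bond or the electron-rich aryl ketone under neutral conditions at 1 atm, freeing both phenols without touching a stereocentre.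

**Compound list**

1 | sinapic acid | COc1cc(/C=C/C(=O)O)cc(OC)c1O | starting material
2 | benzyl (E)-3-(4-benzyloxy-3,5-dimethoxyphenyl)prop-2-enoate | COc1cc(/C=C/C(=O)OCc2ccccc2)cc(OC)c1OCc1ccccc1 | intermediate
3 | (E)-3-(4-benzyloxy-3,5-dimethoxyphenyl)prop-2-en-1-ol | COc1cc(/C=C/CO)cc(OC)c1OCc1ccccc1 | intermediate
4 | [(2R,3R)-3-(4-benzyloxy-3,5-dimethoxyphenyl)oxiran-2-yl]methanol | OC[C@H]1O[C@@H]1c1cc(OC)c(OCc2ccccc2)c(OC)c1 | intermediate
5 | (2S,3R)-3-(4-benzyloxy-3,5-dimethoxyphenyl)oxirane-2-carbaldehyde | O=C[C@H]1O[C@@H]1c1cc(OC)c(OCc2ccccc2)c(OC)c1 | intermediate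
6 | (2R,3R)-2-(4-benzyloxy-3,5-dimethoxyphenyl)-3-ethenyloxirane (trans) | C=C[C@H]1O[C@@H]1c1cc(OC)c(OCc2ccccc2)c(OC)c1 | intermediate
7 | acetosyringone | CC(=O)c1cc(OC)c(O)c(OC)c1 | starting material
8 | 1-(4-benzyloxy-3,5-dimethoxyphenyl)ethanone | CC(=O)c1cc(OC)c(OCc2ccccc2)c(OC)c1 | intermediate
9 | 1-(4-benzyloxy-3,5-dimethoxyphenyl)-3-(diisopropylamino)propan-1-one (Mannich base, not isolated) | CC(C)N(CCC(=O)c1cc(OC)c(OCc2ccccc2)c(OC)c1)C(C)C | intermediate
10 | 1-(4-benzyloxy-3,5-dimethoxyphenyl)prop-2-en-1-one | C=CC(=O)c1cc(OC)c(OCc2ccccc2)c(OC)c1 | intermediate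
11 | (2S,3S,4R)-2-(4-benzyloxy-3,5-dimethoxyphenyl)-4-(4-benzyloxy-3,5-dimethoxybenzoyl)-3-ethenyltetrahydrofuran (2,3-trans-3,4-cis C4 epimer, not isolated) | COc1cc(C(=O)[C@H]2CO[C@H](c3cc(OC)c(OCc4ccccc4)c(OC)c3)[C@H]2C=C)cc(OC)c1OCc1ccccc1 | intermediate
12 | (2S,3S,4S)-2-(4-benzyloxy-3,5-dimethoxyphenyl)-4-(4-benzyloxy-3,5-dimethoxybenzoyl)-3-ethenyltetrahydrofuran (all-trans) | COc1cc(C(=O)[C@@H]2CO[C@H](c3cc(OC)c(OCc4ccccc4)c(OC)c3)[C@H]2C=C)cc(OC)c1OCc1ccccc1 | intermediate
13 | 3-(1,2-dihydroxyethyl) analogue of 12 (ring stereocentres as in 12, new carbinol carbon unassigned, not isolated) | COc1cc(C(=O)[C@@H]2CO[C@H](c3cc(OC)c(OCc4ccccc4)c(OC)c3)[C@H]2C(O)CO)cc(OC)c1OCc1ccccc1 | intermediate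
14 | (2S,3S,4S)-2-(4-benzyloxy-3,5-dimethoxyphenyl)-4-(4-benzyloxy-3,5-dimethoxybenzoyl)tetrahydrofuran-3-carbaldehyde (all-trans) | COc1cc(C(=O)[C@@H]2CO[C@H](c3cc(OC)c(OCc4ccccc4)c(OC)c3)[C@H]2C=O)cc(OC)c1OCc1ccccc1 | intermediate
15 | (2S,3R,4S)-2-(4-benzyloxy-3,5-dimethoxyphenyl)-4-(4-benzyloxy-3,5-dimethoxybenzoyl)-3-(hydroxymethyl)tetrahydrofuran (all-trans) | COc1cc(C(=O)[C@@H]2CO[C@H](c3cc(OC)c(OCc4ccccc4)c(OC)c3)[C@H]2CO)cc(OC)c1OCc1ccccc1 | intermediate
16 | (2S,3R,4S)-2-(4-hydroxy-3,5-dimethoxyphenyl)-4-(4-hydroxy-3,5-dimethoxybenzoyl)-3-(hydroxymethyl)tetrahydrofuran (CID53356211) | COc1cc(C(=O)[C@@H]2CO[C@H](c3cc(OC)c(O)c(OC)c3)[C@H]2CO)cc(OC)c1O | target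

**Step count and risks**

Total step count: 11. Longest linear sequence: 9 steps (steps 1–5, then 8–11); steps 6 and 7 form the second branch.

Steps most likely to fail:

Step 8 (key cycloaddition). The unstabilised ketone enolate formed after the oxa-Michael addition may add to further enone (oligomerisation), or the zwitterion may isomerise by hydride shift before it is captured, so that ring closure onto the allyl unit is outrun. The fallback gives the acceptor a second, removable anion-stabilising group. The cycloaddition then falls in the doubly activated olefin class and the ring-closing nucleophile is a soft, stabilised carbanion. It sets out from ketone 8 and oxirane 6 and comes back at 12. Ketone 8 is α-brominated (CuBr2, EtOAc/CHCl3, reflux) to 2-bromo-1-(4-benzyloxy-3,5-dimethoxyphenyl)ethanone F1. Displacement with PhSO2Na (DMF, rt) gives the β-keto sulfone 1-(4-benzyloxy-3,5-dimethoxyphenyl)-2-(phenylsulfonyl)ethanone F2. Mannich-type methylenation (paraformaldehyde, catalytic piperidine/AcOH) gives 1-(4-benzyloxy-3,5-dimethoxyphenyl)-2-(phenylsulfonyl)prop-2-en-1-one F3, which is used crude. Cycloaddition of F3 with 6 under Pd(PPh3)4 in THF should give the 4-(phenylsulfonyl) analogue of 12 F4, with a quaternary C4 whose configuration is immaterial. Reductive desulfonylation with Al(Hg) in wet THF, followed by brief DBU equilibration at C4, returns 12.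

Step 3 (Sharpless epoxidation). The electron-rich benzylic oxirane may be opened at the benzylic carbon by the Lewis acidic titanium alkoxide medium as it forms. The fallback replaces the electrophilic, metal-mediated epoxidation by an aminocatalytic nucleophilic one. It sets out from allylic alcohol 3 and comes back at 5, so that step 4 is no longer needed. Alcohol 3 is oxidised with MnO2 (CH2Cl2, rt) to (E)-3-(4-benzyloxy-3,5-dimethoxyphenyl)prop-2-enal F5. Treatment with aqueous H2O2 and a diarylprolinol trimethylsilyl ether (10 mol %, CH2Cl2, rt) proceeds by iminium-activated conjugate addition of hydroperoxide and enamine ring closure. The catalyst enantiomer is chosen to deliver the (2S,3R) aldehyde, expected to be the S-configured one. This should give the trans epoxy aldehyde 5 directly under neutral conditions.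

Step 10 (aldehyde-selective reduction). The aryl ketone may be partly reduced as well, or the β-alkoxy aldehyde may epimerise or eliminate before it is reduced. The fallback reduces both carbonyl groups on purpose and re-oxidises only the benzylic alcohol. It sets out from 14 and comes back at 15. Excess NaBH4 (MeOH, 0 °C) should give the diol 2-(4-benzyloxy-3,5-dimethoxyphenyl)-4-[(4-benzyloxy-3,5-dimethoxyphenyl)(hydroxy)methyl]-3-(hydroxymethyl)tetrahydrofuran F6 as a mixture at the new benzylic carbinol. Activated MnO2 (CH2Cl2, rt) should then oxidise the electron-rich secondary benzylic alcohol but not the primary alcohol, returning 15, with a short DBU treatment if C4 needs to be re-equilibrated.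

**Further compounds**

F1 | step 8 | 2-bromo-1-(4-benzyloxy-3,5-dimethoxyphenyl)ethanone | COc1cc(C(=O)CBr)cc(OC)c1OCc1ccccc1
F2 | step 8 | 1-(4-benzyloxy-3,5-dimethoxyphenyl)-2-(phenylsulfonyl)ethanone | COc1cc(C(=O)CS(=O)(=O)c2ccccc2)cc(OC)c1OCc1ccccc1
F3 | step 8 | 1-(4-benzyloxy-3,5-dimethoxyphenyl)-2-(phenylsulfonyl)prop-2-en-1-one | COc1cc(C(=O)C(=C)S(=O)(=O)c2ccccc2)cc(OC)c1OCc1ccccc1
F4 | step 8 | 4-(phenylsulfonyl) analogue of 12 (2-aryl and 3-ethenyl trans as in 12, C4 quaternary and unassigned) | COc1cc(C(=O)C2(S(=O)(=O)c3ccccc3)CO[C@H](c3cc(OC)c(OCc4ccccc4)c(OC)c3)[C@H]2C=C)cc(OC)c1OCc1ccccc1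
F5 | step 3 | (E)-3-(4-benzyloxy-3,5-dimethoxyphenyl)prop-2-enal | COc1cc(/C=C/C=O)cc(OC)c1OCc1ccccc1
F6 | step 10 | 2-(4-benzyloxy-3,5-dimethoxyphenyl)-4-[(4-benzyloxy-3,5-dimethoxyphenyl)(hydroxy)methyl]-3-(hydroxymethyl)tetrahydrofuran (ring stereocentres as in 15, benzylic carbinol unassigned) | COc1cc(C(O)[C@@H]2CO[C@H](c3cc(OC)c(OCc4ccccc4)c(OC)c3)[C@H]2CO)cc(OC)c1OCc1ccccc1
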